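**Retrosynthetic overview** (side chain numbered C1' benzylic to C16'; ring A is the methylhydroquinone ring)
- Target 29 goes back, by redox and deprotection only, to alcohol 25, in which ring A is joined through benzylic C1' to the 2'E alkene C2'=C3'(CH3).
- The strategy rests on the unit ring A–C1'H2–C2'H=C3'(CH3)–C4': benzyl and methyl are cis on this alkene, so C1'–C2' and C3'–CH3 are cut together, leading to terminal alkyne 22 (C2'≡C3'), benzylic chloride 6 and Me3Al.
- Alkyne 22 comes from C4'–C5' propargylation of (2Z)-enal 19; 19 comes from a C12'–C13' bond between nerol-derived allylic chloride 11 and 3-methylbut-2-enal, with 13'R fixed by oxidation and CBS reduction; 6'Z is inherited from nerol and 10'E from E-selective SeO2 oxidation.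
- Chloride 6 comes from 4-methoxy-2-methylphenol by ortho-formylation, O-methylation, reduction and chlorination.
- No ring is formed in the route: ring A is carried from the phenol and only its oxidation level is adjusted at the end.

Key step: step 15

Remark: the C5' carbinol made in step 14 is not controlled and is carried as a mixture of epimers until it is oxidised in step 16, so the SMILES of 22, 24 and 25 leave that centre undefined; 14 is racemic at its carbinol.

**Route**

Step 1
Reactants: 1 4-methoxy-2-methylphenol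
Product: 3 2-hydroxy-5-methoxy-3-methylbenzaldehyde, via 2-(hydroxymethyl)-4-methoxy-6-methylphenol 2 (not isolated)
Conditions: MgCl2, Et3N, (CH2O)n, MeCN, reflux; aq. HCl
Reagents that add atoms: paraformaldehyde (as formaldehyde), C=O
Why: Casnati–Skattebøl ortho-formylation, in which the magnesium phenoxide delivers formaldehyde to the only free ortho carbon and the hydroxymethyl phenoxide 2 is oxidised in place by a second formaldehyde through hydride transfer, so the aldehyde can only enter next to the hydroxyl.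

Step 2
Reactants: 3 2-hydroxy-5-methoxy-3-methylbenzaldehyde
Product: 4 2,5-dimethoxy-3-methylbenzaldehyde
Conditions: MeI, K2CO3, DMF, rt
Reagents that add atoms: iodomethane, CI
Why: Williamson O-methylation of the phenoxide, which is the only acidic site.

Step 3
Reactants: 4 2,5-dimethoxy-3-methylbenzaldehyde
Product: 5 (2,5-dimethoxy-3-methylphenyl)methanol
Conditions: NaBH4, MeOH, 0 °C
Reagents that add atoms: none
Why: Borohydride reduction of an aryl aldehyde to the benzylic alcohol.

Step 4
Reactants: 5 (2,5-dimethoxy-3-methylphenyl)methanol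
Product: 6 1-(chloromethyl)-2,5-dimethoxy-3-methylbenzene
Conditions: SOCl2, pyridine, CH2Cl2, 0 °C
Reagents that add atoms: thionyl chloride, O=S(Cl)Cl
Why: Deoxychlorination of an electron-rich benzylic alcohol with thionyl chloride, with pyridine taking up HCl so that the activated ring is not alkylated by the product.

Step 5
Reactants: 7 nerol
Product: 8 tert-butyl{[(2Z)-3,7-dimethylocta-2,6-dien-1-yl]oxy}dimethylsilane
Conditions: TBSCl, imidazole, CH2Cl2, rt
Reagents that add atoms: tert-butyldimethylsilyl chloride, CC(C)(C)[Si](C)(C)Cl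
Why: Imidazole-promoted silylation of a primary allylic alcohol.

Step 6
Reactants: 8 tert-butyl{[(2Z)-3,7-dimethylocta-2,6-dien-1-yl]oxy}dimethylsilane
Product: 9 (2E,6Z)-8-(tert-butyldimethylsilyloxy)-2,6-dimethylocta-2,6-dien-1-ol
Conditions: SeO2 (cat.), t-BuOOH, salicylic acid (cat.), CH2Cl2, 0 °C to rt, stopped at partial conversion
Reagents that add atoms: tert-butyl hydroperoxide, CC(C)(C)OO; selenium dioxide, O=[Se]=O (catalytic oxygen carrier)
Why: Sharpless catalytic SeO2 allylic oxidation (ene reaction, then [2,3]-sigmatropic shift) should attack the electron-rich terminal alkene at its (E)-methyl group, the C2=C3 alkene being deactivated by the allylic oxygen.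

Step 7
Reactants: 9 (2E,6Z)-8-(tert-butyldimethylsilyloxy)-2,6-dimethylocta-2,6-dien-1-ol
Product: 11 tert-butyl{[(2Z,6E)-8-chloro-3,7-dimethylocta-2,6-dien-1-yl]oxy}dimethylsilane, via allylic mesylate 10 (not isolated)
Conditions: MsCl, 2,4,6-collidine, LiCl, DMF, 0 °C
Reagents that add atoms: lithium chloride, [Li+].[Cl-]; methanesulfonyl chloride, CS(=O)(=O)Cl (mesyl group of 10 only)
Why: Meyers-type chlorination, in which the primary allylic mesylate is displaced by chloride in an SN2 reaction without allylic transposition or change of alkene geometry.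

Step 8
Reactants: 11 tert-butyl{[(2Z,6E)-8-chloro-3,7-dimethylocta-2,6-dien-1-yl]oxy}dimethylsilane; 12 3-methylbut-2-enal
Product: 14 (4RS,6E,10Z)-12-(tert-butyldimethylsilyloxy)-2,6,10-trimethyldodeca-2,6,10-trien-4-ol, via allylbarium chloride 13 (not isolated)
Conditions: BaI2, lithium biphenylide, THF, rt (activated zerovalent barium); 11, −78 °C; 12, −78 °C; aq. NH4Cl
Reagents that add atoms: none
Why: Yamamoto allylbarium addition, in which barium inserts into the allylic chloride at −78 °C with retention of the (E) geometry and the allylbarium attacks the aldehyde carbonyl (1,2-addition) through its unsubstituted α-carbon to give the linear homoallylic alcohol; the carbinol forms racemic and is corrected in steps 9 and 10.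

Step 9
Reactants: 14 (4RS,6E,10Z)-12-(tert-butyldimethylsilyloxy)-2,6,10-trimethyldodeca-2,6,10-trien-4-ol
Product: 15 (6E,10Z)-12-(tert-butyldimethylsilyloxy)-2,6,10-trimethyldodeca-2,6,10-trien-4-one
Conditions: Dess–Martin periodinane, pyridine, CH2Cl2, 0 °C to rt
Reagents that add atoms: none
Why: Dess–Martin oxidation under buffered, non-enolising conditions, so that the β,γ-alkene C6=C7 should stay out of conjugation.

Step 10
Reactants: 15 (6E,10Z)-12-(tert-butyldimethylsilyloxy)-2,6,10-trimethyldodeca-2,6,10-trien-4-one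
Product: 16 (4R,6E,10Z)-12-(tert-butyldimethylsilyloxy)-2,6,10-trimethyldodeca-2,6,10-trien-4-ol
Conditions: (S)-2-methyl-CBS-oxazaborolidine, i.e. (3aS)-1-methyl-3,3-diphenyltetrahydro-1H,3H-pyrrolo[1,2-c][1,3,2]oxazaborole (20 mol %), catecholborane, toluene, −78 °C; MeOH, then aq. NaOH
Reagents that add atoms: none
Why: Corey–Bakshi–Shibata reduction, in which the ketone binds the (S)-oxazaborolidine with its isobutenyl group as the large and the allylic CH2 as the small substituent, and hydride from the boron-bound catecholborane is delivered to the face that gives the 4R carbinol (the sense known for alkenyl ketones).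

Step 11
Reactants: 16 (4R,6E,10Z)-12-(tert-butyldimethylsilyloxy)-2,6,10-trimethyldodeca-2,6,10-trien-4-ol
Product: 17 (4R,6E,10Z)-4,12-bis(tert-butyldimethylsilyloxy)-2,6,10-trimethyldodeca-2,6,10-triene
Conditions: TBSCl, imidazole, DMF, rt
Reagents that add atoms: tert-butyldimethylsilyl chloride, CC(C)(C)[Si](C)(C)Cl
Why: Silylation of the secondary allylic alcohol under basic conditions that do not ionise the C–O bond, so the 4R centre is kept.

Step 12
Reactants: 17 (4R,6E,10Z)-4,12-bis(tert-butyldimethylsilyloxy)-2,6,10-trimethyldodeca-2,6,10-triene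
Product: 18 (2Z,6E,9R)-9-(tert-butyldimethylsilyloxy)-3,7,11-trimethyldodeca-2,6,10-trien-1-ol
Conditions: HF·pyridine, pyridine, THF, 0 °C, monitored and stopped at monodesilylation
Reagents that add atoms: none
Why: Selective fluoride desilylation, since the unhindered primary silyl ether should be cleaved much faster than the branched secondary one.

Step 13
Reactants: 18 (2Z,6E,9R)-9-(tert-butyldimethylsilyloxy)-3,7,11-trimethyldodeca-2,6,10-trien-1-ol
Product: 19 (2Z,6E,9R)-9-(tert-butyldimethylsilyloxy)-3,7,11-trimethyldodeca-2,6,10-trienal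
Conditions: MnO2 (activated, excess), CH2Cl2, rt
Reagents that add atoms: none
Why: Allylic oxidation with MnO2 is neutral and heterogeneous and should give the (2Z)-enal without Z/E equilibration, as in the oxidation of nerol to neral.

Step 14
Reactants: 19 (2Z,6E,9R)-9-(tert-butyldimethylsilyloxy)-3,7,11-trimethyldodeca-2,6,10-trienal; 20 propargyl bromide
Product: 22 (4RS,5Z,9E,12R)-12-(tert-butyldimethylsilyloxy)-6,10,14-trimethylpentadeca-5,9,13-trien-1-yn-4-ol, via allenylzinc bromide 21 (not isolated)
Conditions: Zn dust, THF, 0 °C to rt (Barbier mode); aq. NH4Cl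
Reagents that add atoms: none
Why: Zinc Barbier propargylation, in which the allenylzinc bromide adds by SE2' to the aldehyde carbonyl (1,2-addition) to give the homopropargylic alcohol; the new C4 carbinol is formed without control, which is acceptable because it is oxidised in step 16.

Step 15
Reactants: 22 (4RS,5Z,9E,12R)-12-(tert-butyldimethylsilyloxy)-6,10,14-trimethylpentadeca-5,9,13-trien-1-yn-4-ol; 6 1-(chloromethyl)-2,5-dimethoxy-3-methylbenzene; 23 trimethylaluminium
Product: 25 (2E,5RS,6Z,10E,13R)-13-(tert-butyldimethylsilyloxy)-1-(2,5-dimethoxy-3-methylphenyl)-3,7,11,15-tetramethylhexadeca-2,6,10,14-tetraen-5-ol, via syn-alkenylalane 24 (not isolated)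
Conditions: Me3Al (3.5 equiv), Cp2ZrCl2 (25 mol %), ClCH2CH2Cl, 0 °C to rt; volatiles removed in vacuo; THF, 6, zerovalent nickel from NiCl2(PPh3)2 (5 mol %) and n-BuLi (10 mol %), 0 °C to rt; aq. Rochelle salt
Reagents that add atoms: trimethylaluminium 23, C[Al](C)C
Why: The first equivalent of Me3Al converts the C5' hydroxyl into its dimethylaluminium alkoxide with loss of methane, and the methylzirconocene species formed from Cp2ZrCl2 and Me3Al then adds methyl and metal syn across the terminal alkyne, methyl to the internal carbon C3' and the metal (passed on to aluminium) to C2', giving alane 24. Zerovalent nickel inserts into the benzylic C–Cl bond of 6, the alkenyl group moves from aluminium to nickel with retention, and reductive elimination forms C1'–C2'. The closest known reaction type is the Negishi zirconium-catalysed methylalumination of terminal alkynes followed by nickel-catalysed coupling of the alkenylalane with benzylic chlorides, the established way of attaching polyprenyl chains to protected hydroquinones. No ring is closed and no stereocentre is created; the only stereochemical outcome is the 2'E geometry, which follows from syn addition plus stereoretentive coupling, so that benzyl ends up cis to the new methyl. The step needs methyl delivery to C3', which the terminal alkyne secures, and chemoselectivity over the three trisubstituted alkenes, which do not carbometalate under these conditions. The mixture is kept at or below room temperature so that the syn alane does not equilibrate through alkoxide chelation, and excess Me3Al is stripped before the coupling so that methyl transfer to 6 does not compete.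

Step 16
Reactants: 25 (2E,5RS,6Z,10E,13R)-13-(tert-butyldimethylsilyloxy)-1-(2,5-dimethoxy-3-methylphenyl)-3,7,11,15-tetramethylhexadeca-2,6,10,14-tetraen-5-ol
Product: 26 (2E,6Z,10E,13R)-13-(tert-butyldimethylsilyloxy)-1-(2,5-dimethoxy-3-methylphenyl)-3,7,11,15-tetramethylhexadeca-2,6,10,14-tetraen-5-one
Conditions: Dess–Martin periodinane, pyridine, CH2Cl2, 0 °C
Reagents that add atoms: none
Why: Dess–Martin oxidation converges both C5' epimers to the ketone under buffered, non-enolising conditions that should leave the 6'Z enone and the skipped 2'E alkene unisomerised.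

Step 17
Reactants: 26 (2E,6Z,10E,13R)-13-(tert-butyldimethylsilyloxy)-1-(2,5-dimethoxy-3-methylphenyl)-3,7,11,15-tetramethylhexadeca-2,6,10,14-tetraen-5-one
Product: 27 (2E,6Z,10E,13R)-1-(2,5-dimethoxy-3-methylphenyl)-13-hydroxy-3,7,11,15-tetramethylhexadeca-2,6,10,14-tetraen-5-one
Conditions: HF·pyridine, pyridine, THF, 0 °C to rt
Reagents that add atoms: none
Why: Fluoride desilylation driven by Si–F bond formation, run with pyridine-buffered HF·pyridine so that no base is present to isomerise the Z-enone or move the β,γ-alkene.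

Step 18
Reactants: 27 (2E,6Z,10E,13R)-1-(2,5-dimethoxy-3-methylphenyl)-13-hydroxy-3,7,11,15-tetramethylhexadeca-2,6,10,14-tetraen-5-one
Product: 28 2-[(2E,6Z,10E,13R)-13-hydroxy-3,7,11,15-tetramethyl-5-oxohexadeca-2,6,10,14-tetraen-1-yl]-6-methylcyclohexa-2,5-diene-1,4-dione
Conditions: (NH4)2Ce(NO3)6 (2.5 equiv), MeCN/H2O, 0 °C
Reagents that add atoms: water, O
Why: Oxidative demethylation of the hydroquinone dimethyl ether by tetravalent cerium (two one-electron oxidations, ipso attack of water, loss of methanol), a reaction that tolerates isolated trisubstituted alkenes, ketones and secondary alcohols in polyprenyl quinone chemistry.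

Step 19
Reactants: 28 2-[(2E,6Z,10E,13R)-13-hydroxy-3,7,11,15-tetramethyl-5-oxohexadeca-2,6,10,14-tetraen-1-yl]-6-methylcyclohexa-2,5-diene-1,4-dione
Product: 29 2-[(2E,6Z,10E,13R)-13-hydroxy-3,7,11,15-tetramethyl-5-oxohexadeca-2,6,10,14-tetraen-1-yl]-6-methylbenzene-1,4-diol
Conditions: Na2S2O4, Et2O/H2O, rt, argon
Reagents that add atoms: none
Why: Two-electron reduction of the quinone by dithionite in a two-phase system should give the hydroquinone quickly at room temperature without touching the enone; the product is kept under inert gas.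

**Compound list**

1 | 4-methoxy-2-methylphenol | COc1ccc(O)c(C)c1 | starting material
2 | 2-(hydroxymethyl)-4-methoxy-6-methylphenol (as its magnesium phenoxide) | COc1cc(C)c(O)c(CO)c1 | intermediate (not isolated)
3 | 2-hydroxy-5-methoxy-3-methylbenzaldehyde | COc1cc(C)c(O)c(C=O)c1 | intermediate
4 | 2,5-dimethoxy-3-methylbenzaldehyde | COc1cc(C)c(OC)c(C=O)c1 | intermediate
5 | (2,5-dimethoxy-3-methylphenyl)methanol | COc1cc(C)c(OC)c(CO)c1 | intermediate
6 | 1-(chloromethyl)-2,5-dimethoxy-3-methylbenzene | COc1cc(C)c(OC)c(CCl)c1 | intermediate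
7 | nerol, (2Z)-3,7-dimethylocta-2,6-dien-1-ol | CC(C)=CCC/C(C)=C\CO | starting material
8 | tert-butyl{[(2Z)-3,7-dimethylocta-2,6-dien-1-yl]oxy}dimethylsilane | CC(C)=CCC/C(C)=C\CO[Si](C)(C)C(C)(C)C | intermediate
9 | (2E,6Z)-8-(tert-butyldimethylsilyloxy)-2,6-dimethylocta-2,6-dien-1-ol | OC/C(C)=C/CC/C(C)=C\CO[Si](C)(C)C(C)(C)C | intermediate
10 | (2E,6Z)-8-(tert-butyldimethylsilyloxy)-2,6-dimethylocta-2,6-dien-1-yl methanesulfonate | CS(=O)(=O)OC/C(C)=C/CC/C(C)=C\CO[Si](C)(C)C(C)(C)C | intermediate (not isolated)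
11 | tert-butyl{[(2Z,6E)-8-chloro-3,7-dimethylocta-2,6-dien-1-yl]oxy}dimethylsilane | ClC/C(C)=C/CC/C(C)=C\CO[Si](C)(C)C(C)(C)C | intermediate
12 | 3-methylbut-2-enal | CC(C)=CC=O | starting material
13 | [(2E,6Z)-8-(tert-butyldimethylsilyloxy)-2,6-dimethylocta-2,6-dien-1-yl]barium chloride | Cl[Ba]C/C(C)=C/CC/C(C)=C\CO[Si](C)(C)C(C)(C)C | intermediate (not isolated)
14 | (4RS,6E,10Z)-12-(tert-butyldimethylsilyloxy)-2,6,10-trimethyldodeca-2,6,10-trien-4-ol | CC(C)=CC(O)C/C(C)=C/CC/C(C)=C\CO[Si](C)(C)C(C)(C)C | intermediate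
15 | (6E,10Z)-12-(tert-butyldimethylsilyloxy)-2,6,10-trimethyldodeca-2,6,10-trien-4-one | CC(C)=CC(=O)C/C(C)=C/CC/C(C)=C\CO[Si](C)(C)C(C)(C)C | intermediate
16 | (4R,6E,10Z)-12-(tert-butyldimethylsilyloxy)-2,6,10-trimethyldodeca-2,6,10-trien-4-ol | CC(C)=C[C@H](O)C/C(C)=C/CC/C(C)=C\CO[Si](C)(C)C(C)(C)C | intermediate
17 | (4R,6E,10Z)-4,12-bis(tert-butyldimethylsilyloxy)-2,6,10-trimethyldodeca-2,6,10-triene | CC(C)=C[C@H](O[Si](C)(C)C(C)(C)C)C/C(C)=C/CC/C(C)=C\CO[Si](C)(C)C(C)(C)C | intermediate
18 | (2Z,6E,9R)-9-(tert-butyldimethylsilyloxy)-3,7,11-trimethyldodeca-2,6,10-trien-1-ol | CC(C)=C[C@H](O[Si](C)(C)C(C)(C)C)C/C(C)=C/CC/C(C)=C\CO | intermediate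
19 | (2Z,6E,9R)-9-(tert-butyldimethylsilyloxy)-3,7,11-trimethyldodeca-2,6,10-trienal | CC(C)=C[C@H](O[Si](C)(C)C(C)(C)C)C/C(C)=C/CC/C(C)=C\C=O | intermediate
20 | propargyl bromide, 3-bromoprop-1-yne | C#CCBr | starting material
21 | allenylzinc bromide, bromo(propa-1,2-dien-1-yl)zinc | C=C=C[Zn]Br | intermediate (not isolated)
22 | (4RS,5Z,9E,12R)-12-(tert-butyldimethylsilyloxy)-6,10,14-trimethylpentadeca-5,9,13-trien-1-yn-4-ol | CC(C)=C[C@H](O[Si](C)(C)C(C)(C)C)C/C(C)=C/CC/C(C)=C\C(O)CC#C | intermediate
23 | trimethylaluminium | C[Al](C)C | starting material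
24 | dimethylaluminium (1E,4RS,5Z,9E,12R)-12-(tert-butyldimethylsilyloxy)-1-(dimethylalumanyl)-2,6,10,14-tetramethylpentadeca-1,5,9,13-tetraen-4-olate | CC(C)=C[C@H](O[Si](C)(C)C(C)(C)C)C/C(C)=C/CC/C(C)=C\C(O[Al](C)C)C/C(C)=C/[Al](C)C | intermediate (not isolated)
25 | (2E,5RS,6Z,10E,13R)-13-(tert-butyldimethylsilyloxy)-1-(2,5-dimethoxy-3-methylphenyl)-3,7,11,15-tetramethylhexadeca-2,6,10,14-tetraen-5-ol | CC(C)=C[C@H](O[Si](C)(C)C(C)(C)C)C/C(C)=C/CC/C(C)=C\C(O)C/C(C)=C/Cc1cc(OC)cc(C)c1OC | intermediate
26 | (2E,6Z,10E,13R)-13-(tert-butyldimethylsilyloxy)-1-(2,5-dimethoxy-3-methylphenyl)-3,7,11,15-tetramethylhexadeca-2,6,10,14-tetraen-5-one | CC(C)=C[C@H](O[Si](C)(C)C(C)(C)C)C/C(C)=C/CC/C(C)=C\C(=O)C/C(C)=C/Cc1cc(OC)cc(C)c1OC | intermediate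
27 | (2E,6Z,10E,13R)-1-(2,5-dimethoxy-3-methylphenyl)-13-hydroxy-3,7,11,15-tetramethylhexadeca-2,6,10,14-tetraen-5-one | CC(C)=C[C@H](O)C/C(C)=C/CC/C(C)=C\C(=O)C/C(C)=C/Cc1cc(OC)cc(C)c1OC | intermediate
28 | 2-[(2E,6Z,10E,13R)-13-hydroxy-3,7,11,15-tetramethyl-5-oxohexadeca-2,6,10,14-tetraen-1-yl]-6-methylcyclohexa-2,5-diene-1,4-dione | CC(C)=C[C@H](O)C/C(C)=C/CC/C(C)=C\C(=O)C/C(C)=C/CC1=CC(=O)C=C(C)C1=O | intermediate
29 | 2-[(2E,6Z,10E,13R)-13-hydroxy-3,7,11,15-tetramethyl-5-oxohexadeca-2,6,10,14-tetraen-1-yl]-6-methylbenzene-1,4-diol | CC(C)=C[C@H](O)C/C(C)=C/CC/C(C)=C\C(=O)C/C(C)=C/Cc1cc(O)cc(C)c1O | target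

**Step count**

Total: 19 steps. Longest linear sequence: 15 steps (nerol 7 to 29, steps 5 to 19); the ring A branch (steps 1 to 4) joins in step 15.

**Steps most likely to fail**

Step 15. The benzylnickel intermediate may take up methyl instead of the alkenyl group from residual methylaluminium species, or transmetalation of the alkoxide-bearing alane may be slow, so that chloride 6 is used up unproductively. On long standing the syn alane may also drift towards the alkoxide-chelated anti isomer and erode the 2'E geometry. The fallback separates the two events and reverses the polarity of the coupling. It sets out from 22 and 6. Alkyne 22 is methylaluminated as in step 15 and alane 24 is quenched with I2 in THF at −30 °C to give (1E,4RS,5Z,9E,12R)-12-(tert-butyldimethylsilyloxy)-1-iodo-2,6,10,14-tetramethylpentadeca-1,5,9,13-tetraen-4-ol F1, which can be purified and its geometry checked. Chloride 6 is converted with zinc dust and LiCl in THF into chloro[(2,5-dimethoxy-3-methylphenyl)methyl]zinc F2. Negishi coupling of F1 with excess F2 under Pd(PPh3)4 in THF at rt should proceed with retention of alkene geometry and comes back to the route at 25.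

Step 8. Barium insertion may be accompanied by Wurtz-type homocoupling of the allylic chloride or by reductive cleavage of the allylic silyl ether, and any warming would let the allylbarium lose its geometry or its α-regioselectivity. The fallback reverses the polarity of the C12'–C13' bond and delivers the ketone directly. It sets out from 12 and 11. Aldehyde 12 is converted with propane-1,3-dithiol and BF3·OEt2 in CH2Cl2 at −20 °C into 2-(2-methylprop-1-en-1-yl)-1,3-dithiane F3. Deprotonation with n-BuLi in THF at −30 °C gives 2-lithio-2-(2-methylprop-1-en-1-yl)-1,3-dithiane F4. Alkylation with 11 at −78 °C, expected at the dithiane carbon, gives tert-butyl{[(2Z,6E)-3,7-dimethyl-8-[2-(2-methylprop-1-en-1-yl)-1,3-dithian-2-yl]octa-2,6-dien-1-yl]oxy}dimethylsilane F5. Hydrolysis with MeI and CaCO3 in aqueous MeCN comes back to the route at enone 15, so that steps 8 and 9 are both replaced.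

Step 10. The two ketone substituents, an allylic CH2 and an isobutenyl group, may not differ enough for the oxazaborolidine, giving poor facial selectivity at C13'. The fallback sets this centre by auxiliary-controlled alkylation instead of reduction. It sets out from 11.
- Finkelstein exchange (NaI, acetone) gives tert-butyl{[(2Z,6E)-8-iodo-3,7-dimethylocta-2,6-dien-1-yl]oxy}dimethylsilane F6.
- The known imide (4S)-4-benzyl-3-[(4-methoxybenzyloxy)acetyl]-1,3-oxazolidin-2-one is deprotonated with NaN(SiMe3)2 in THF at −78 °C to its sodium (Z)-enolate F7. Alkylation with F6, on the face away from the benzyl group, gives (4S)-4-benzyl-3-[(2R,4E,8Z)-10-(tert-butyldimethylsilyloxy)-2-(4-methoxybenzyloxy)-4,8-dimethyldeca-4,8-dienoyl]-1,3-oxazolidin-2-one F8, whose minor diastereomer can be removed by chromatography.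
- LiBH4 in wet Et2O removes the auxiliary and gives (2R,4E,8Z)-10-(tert-butyldimethylsilyloxy)-2-(4-methoxybenzyloxy)-4,8-dimethyldeca-4,8-dien-1-ol F9.
- Dess–Martin oxidation gives (2R,4E,8Z)-10-(tert-butyldimethylsilyloxy)-2-(4-methoxybenzyloxy)-4,8-dimethyldeca-4,8-dienal F10.
- Wittig reaction at −78 °C with isopropylidene(triphenyl)phosphorane F11, made from isopropyltriphenylphosphonium iodide and n-BuLi, gives tert-butyl{[(2Z,6E,9R)-9-(4-methoxybenzyloxy)-3,7,11-trimethyldodeca-2,6,10-trien-1-yl]oxy}dimethylsilane F12.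
- DDQ in CH2Cl2 with pH 7 buffer removes the 4-methoxybenzyl group and comes back to the route at 16.

**Further compounds**

F1 | step 15 | (1E,4RS,5Z,9E,12R)-12-(tert-butyldimethylsilyloxy)-1-iodo-2,6,10,14-tetramethylpentadeca-1,5,9,13-tetraen-4-ol | CC(C)=C[C@H](O[Si](C)(C)C(C)(C)C)C/C(C)=C/CC/C(C)=C\C(O)C/C(C)=C/I
F2 | step 15 | chloro[(2,5-dimethoxy-3-methylphenyl)methyl]zinc | COc1cc(C)c(OC)c(C[Zn]Cl)c1
F3 | step 8 | 2-(2-methylprop-1-en-1-yl)-1,3-dithiane | CC(C)=CC1SCCCS1
F4 | step 8 | 2-lithio-2-(2-methylprop-1-en-1-yl)-1,3-dithiane | [Li]C1(C=C(C)C)SCCCS1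
F5 | step 8 | tert-butyl{[(2Z,6E)-3,7-dimethyl-8-[2-(2-methylprop-1-en-1-yl)-1,3-dithian-2-yl]octa-2,6-dien-1-yl]oxy}dimethylsilane | CC(C)=CC1(C/C(C)=C/CC/C(C)=C\CO[Si](C)(C)C(C)(C)C)SCCCS1
F6 | step 10 | tert-butyl{[(2Z,6E)-8-iodo-3,7-dimethylocta-2,6-dien-1-yl]oxy}dimethylsilane | IC/C(C)=C/CC/C(C)=C\CO[Si](C)(C)C(C)(C)C
F7 | step 10 | sodium (Z)-enolate of (4S)-4-benzyl-3-[(4-methoxybenzyloxy)acetyl]-1,3-oxazolidin-2-one | [Na+].[O-]/C(=C\OCc1ccc(OC)cc1)N1C(=O)OC[C@@H]1Cc1ccccc1
F8 | step 10 | (4S)-4-benzyl-3-[(2R,4E,8Z)-10-(tert-butyldimethylsilyloxy)-2-(4-methoxybenzyloxy)-4,8-dimethyldeca-4,8-dienoyl]-1,3-oxazolidin-2-one | O=C1OC[C@H](Cc2ccccc2)N1C(=O)[C@H](OCc1ccc(OC)cc1)C/C(C)=C/CC/C(C)=C\CO[Si](C)(C)C(C)(C)C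
F9 | step 10 | (2R,4E,8Z)-10-(tert-butyldimethylsilyloxy)-2-(4-methoxybenzyloxy)-4,8-dimethyldeca-4,8-dien-1-ol | OC[C@H](OCc1ccc(OC)cc1)C/C(C)=C/CC/C(C)=C\CO[Si](C)(C)C(C)(C)C
F10 | step 10 | (2R,4E,8Z)-10-(tert-butyldimethylsilyloxy)-2-(4-methoxybenzyloxy)-4,8-dimethyldeca-4,8-dienal | O=C[C@H](OCc1ccc(OC)cc1)C/C(C)=C/CC/C(C)=C\CO[Si](C)(C)C(C)(C)C
F11 | step 10 | isopropylidene(triphenyl)phosphorane | CC(C)=P(c1ccccc1)(c1ccccc1)c1ccccc1
F12 | step 10 | tert-butyl{[(2Z,6E,9R)-9-(4-methoxybenzyloxy)-3,7,11-trimethyldodeca-2,6,10-trien-1-yl]oxy}dimethylsilane | CC(C)=C[C@H](OCc1ccc(OC)cc1)C/C(C)=C/CC/C(C)=C\CO[Si](C)(C)C(C)(C)C
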